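**Retrosynthetic overview**
1. Locants follow the target's name as an 11-oxabicyclo[8.1.0]undec-4-ene (C-1/C-10 oxirane, C-2 ester carbinol, C-3 CH–iPr, C-4=C-5 E-alkene, C-6 tertiary carbinol). The ester C–O bond is cut last, giving the macrocyclic epoxy diol and TBS-protected 4-hydroxybenzoic acid.
2. The ten-membered ring is opened at C-4=C-5 (ring-closing metathesis of an acyclic epoxy diene diol); this ring is formed last.
3. Key disconnection C-2–C-3: intermolecular Evans syn aldol between an N-isovaleryl oxazolidinone and a cis-epoxy aldehyde; it sets C-2 and C-3, and the acyl carbon becomes C-4.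
4. The oxirane (first ring formed, C-1/C-10) comes from Sharpless epoxidation of a Z-allylic alcohol, itself made by methylcuprate addition to an ynoate built by acetylide alkylation.
5. C-5 to C-9 and the C-6 stereocentre come from (R)-linalool.

Assumption: commercial (R)-(−)-linalool of ≥97% ee is used, so C-6 needs no separate asymmetric step.

**Step 1**
Reactants: 1 (R)-(−)-linalool
Product: 2 (3R)-3,7-dimethyl-3-[(triethylsilyl)oxy]octa-1,6-diene
Conditions: TESOTf, 2,6-lutidine, CH2Cl2, −78 → 0 °C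
Reagents that add atoms: triethylsilyl trifluoromethanesulfonate (TESOTf), CC[Si](CC)(CC)OS(=O)(=O)C(F)(F)F
Why: O-silylation with a silyl triflate and a hindered pyridine base protects even a tertiary allylic alcohol cleanly and leaves the C-6 stereocentre untouched.

**Step 2**
Reactants: 2 (3R)-3,7-dimethyl-3-[(triethylsilyl)oxy]octa-1,6-diene
Product: 4 (4R)-4-methyl-4-[(triethylsilyl)oxy]hex-5-en-1-ol, via aldehyde 3 (not isolated)
Conditions: O3, CH2Cl2/MeOH (4:1), −78 °C, Sudan Red 7B end-point; then NaBH4, −78 → 0 °C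
Reagents that add atoms: ozone, [O-][O+]=O
Why: Chemoselective ozonolysis, because ozone attacks the electron-rich trisubstituted alkene far faster than the hindered vinyl group on the quaternary carbon, and the reductive work-up takes the peroxidic intermediate through aldehyde 3 to the primary alcohol.

**Step 3**
Reactants: 4 (4R)-4-methyl-4-[(triethylsilyl)oxy]hex-5-en-1-ol
Product: 5 (3R)-6-iodo-3-methyl-3-[(triethylsilyl)oxy]hex-1-ene
Conditions: I2, PPh3, imidazole, CH2Cl2, 0 °C → rt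
Reagents that add atoms: iodine, II
Why: Appel-type iodination (SN2 on the activated primary oxyphosphonium) under imidazole buffering, which the tertiary silyl ether tolerates.

**Step 4**
Reactants: 5 (3R)-6-iodo-3-methyl-3-[(triethylsilyl)oxy]hex-1-ene
Product: 6 (3R)-3-methyl-3-[(triethylsilyl)oxy]oct-1-en-7-yne
Conditions: LiC≡CH·H2NCH2CH2NH2, DMSO, 10 °C → rt
Reagents that add atoms: lithium acetylide (ethylenediamine complex), [Li]C#C
Why: SN2 alkylation of lithium acetylide by an unhindered primary iodide in DMSO, adding the two carbons that become C-10 and C-1.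

**Step 5**
Reactants: 6 (3R)-3-methyl-3-[(triethylsilyl)oxy]oct-1-en-7-yne
Product: 8 methyl (7R)-7-methyl-7-[(triethylsilyl)oxy]non-8-en-2-ynoate, via lithium acetylide 7 (not isolated)
Conditions: n-BuLi, THF, −78 °C; then ClCO2Me, −78 → 0 °C
Reagents that add atoms: methyl chloroformate, COC(=O)Cl
Why: Deprotonation of the terminal alkyne and C-acylation with a chloroformate gives the ynoate, whose ester carbon becomes C-2.

**Step 6**
Reactants: 8 methyl (7R)-7-methyl-7-[(triethylsilyl)oxy]non-8-en-2-ynoate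
Product: 9 methyl (2Z,7R)-3,7-dimethyl-7-[(triethylsilyl)oxy]nona-2,8-dienoate
Conditions: Me2CuLi (from MeLi and CuI), THF, −78 °C; MeOH then aq. NH4Cl at −78 °C
Reagents that add atoms: lithium dimethylcuprate, [Li+].C[Cu-]C
Why: Conjugate carbocupration of the ynoate is a stereospecific syn addition, and cold protonation of the alkenylcopper keeps methyl and the new vinylic H cis, so the chain and the ester end up cis (Z).

**Step 7**
Reactants: 9 methyl (2Z,7R)-3,7-dimethyl-7-[(triethylsilyl)oxy]nona-2,8-dienoate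
Product: 10 (2Z,7R)-3,7-dimethyl-7-[(triethylsilyl)oxy]nona-2,8-dien-1-ol
Conditions: i-Bu2AlH, CH2Cl2, −78 → −20 °C; aq. KNaC4H4O6 work-up
Reagents that add atoms: none
Why: 1,2-reduction of the enoate with a dialkylaluminium hydride gives the allylic alcohol without touching the alkene geometry.

**Step 8**
Reactants: 10 (2Z,7R)-3,7-dimethyl-7-[(triethylsilyl)oxy]nona-2,8-dien-1-ol
Product: 11 [(2R,3S)-3-methyl-3-{(4R)-4-methyl-4-[(triethylsilyl)oxy]hex-5-en-1-yl}oxiran-2-yl]methanol
Conditions: Ti(OiPr)4 (10 mol %), D-(−)-diethyl tartrate (12 mol %), t-BuOOH (anhydrous, isooctane), 4 Å molecular sieves, CH2Cl2, −20 °C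
Reagents that add atoms: tert-butyl hydroperoxide, CC(C)(C)OO
Why: Sharpless asymmetric epoxidation with the D-tartrate delivers oxygen to the face that gives the (2R,3S) epoxide (the mirror image of the nerol/L-tartrate case), the syn addition turns the Z geometry into the cis oxirane, and the isolated vinyl group is inert.

**Step 9**
Reactants: 11 [(2R,3S)-3-methyl-3-{(4R)-4-methyl-4-[(triethylsilyl)oxy]hex-5-en-1-yl}oxiran-2-yl]methanol
Product: 12 (2S,3S)-3-methyl-3-{(4R)-4-methyl-4-[(triethylsilyl)oxy]hex-5-en-1-yl}oxirane-2-carbaldehyde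
Conditions: PhI(OAc)2, TEMPO (10 mol %), CH2Cl2, rt; used crude
Reagents that add atoms: none
Why: Oxoammonium (TEMPO) oxidation stops at the aldehyde under non-aqueous, nearly neutral conditions that spare the oxirane and silyl ether (the descriptor at the oxirane CH changes only through CIP priorities).

**Step 10**
Reactants: 13 (R)-4-benzyl-1,3-oxazolidin-2-one; 14 3-methylbutanoyl chloride
Product: 16 (4R)-4-benzyl-3-(3-methylbutanoyl)-1,3-oxazolidin-2-one, via N-lithio oxazolidinone 15 (not isolated)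
Conditions: n-BuLi, THF, −78 °C; then 14, −78 → 0 °C
Reagents that add atoms: none
Why: N-acylation of the lithiated auxiliary by the acid chloride gives the aldol donor.

**Step 11**
Reactants: 16 (4R)-4-benzyl-3-(3-methylbutanoyl)-1,3-oxazolidin-2-one; 12 (2S,3S)-3-methyl-3-{(4R)-4-methyl-4-[(triethylsilyl)oxy]hex-5-en-1-yl}oxirane-2-carbaldehyde
Product: 18 (4R)-4-benzyl-3-[(2R)-2-{(R)-hydroxy[(2R,3S)-3-methyl-3-{(4R)-4-methyl-4-[(triethylsilyl)oxy]hex-5-en-1-yl}oxiran-2-yl]methyl}-3-methylbutanoyl]-1,3-oxazolidin-2-one, via Z-boron enolate 17 (not isolated)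
Conditions: Bu2BOTf, i-Pr2NEt, CH2Cl2, 0 °C; then 12, −78 → 0 °C; pH 7 buffer, MeOH, 30% H2O2, 0 °C
Reagents that add atoms: none
Why: Evans syn aldol, in which the Z-boron enolate reacts through a Zimmerman–Traxler chair on the face away from the benzyl group to set C-3 and C-2 syn, and the Felkin–Anh/Cornforth preference of the cis-epoxy aldehyde (attack anti to the oxirane C–O) favours the same erythro epoxy alcohol, so the pairing is matched.

**Step 12**
Reactants: 18 aldol adduct
Product: 19 (4R)-4-benzyl-3-[(2R)-3-methyl-2-{(R)-[(2R,3S)-3-methyl-3-{(4R)-4-methyl-4-[(triethylsilyl)oxy]hex-5-en-1-yl}oxiran-2-yl][(triethylsilyl)oxy]methyl}butanoyl]-1,3-oxazolidin-2-one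
Conditions: TESCl, imidazole, DMAP (cat.), DMF, rt
Reagents that add atoms: chlorotriethylsilane, CC[Si](Cl)(CC)CC
Why: Lewis-acid-free silylation caps the C-2 hydroxyl, which blocks retro-aldol and epoxide migration (Payne) in the following basic steps.

**Step 13**
Reactants: 19 silylated aldol adduct
Product: 20 (2S)-3-methyl-2-{(R)-[(2R,3S)-3-methyl-3-{(4R)-4-methyl-4-[(triethylsilyl)oxy]hex-5-en-1-yl}oxiran-2-yl][(triethylsilyl)oxy]methyl}butan-1-ol
Conditions: LiBH4, MeOH (1 equiv), THF, 0 °C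
Reagents that add atoms: none
Why: Reductive cleavage of the imide at the exocyclic carbonyl by lithium borohydride gives the primary alcohol and the recoverable auxiliary without opening the trisubstituted oxirane.

**Step 14**
Reactants: 20 primary alcohol
Product: 21 (2R)-3-methyl-2-{(R)-[(2R,3S)-3-methyl-3-{(4R)-4-methyl-4-[(triethylsilyl)oxy]hex-5-en-1-yl}oxiran-2-yl][(triethylsilyl)oxy]methyl}butanal
Conditions: Dess–Martin periodinane, pyridine, CH2Cl2, 0 °C → rt; used at once
Reagents that add atoms: none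
Why: Buffered Dess–Martin oxidation gives the hindered α-branched aldehyde without epimerising C-3 (descriptor change is only a CIP effect).

**Step 15**
Reactants: 21 aldehyde
Product: 22 (3R)-3-methyl-6-[(2S,3R)-2-methyl-3-{(1R,2S)-2-(propan-2-yl)-1-[(triethylsilyl)oxy]but-3-en-1-yl}oxiran-2-yl]-3-[(triethylsilyl)oxy]hex-1-ene
Conditions: Ph3PCH3Br, KN(SiMe3)2, THF, 0 °C; then 21, −78 → 0 °C
Reagents that add atoms: methyltriphenylphosphonium bromide, C[P+](c1ccccc1)(c1ccccc1)c1ccccc1.[Br-]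
Why: Wittig methylenation with the small non-stabilised ylide at low temperature converts the aldehyde carbon (C-4) into a vinyl group faster than the hindered α-centre can epimerise.

**Step 16**
Reactants: 22 bis(triethylsilyl) diene
Product: 23 (1R,2S)-1-{(2R,3S)-3-[(4R)-4-hydroxy-4-methylhex-5-en-1-yl]-3-methyloxiran-2-yl}-2-(propan-2-yl)but-3-en-1-ol
Conditions: TBAF, THF, 0 °C → rt
Reagents that add atoms: none
Why: Fluoride desilylation frees both hydroxyls under conditions that do not touch the oxirane, so that the tertiary allylic alcohol can assist the metathesis.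

**Step 17**
Reactants: 23 diene diol
Product: 24 (1R,2R,3S,4E,6R,10S)-6,10-dimethyl-3-(propan-2-yl)-11-oxabicyclo[8.1.0]undec-4-ene-2,6-diol
Conditions: second-generation Hoveyda–Grubbs catalyst RuCl2(H2IMes)(=CH-C6H4-2-OiPr) (10 mol %), toluene (1 mM), 80 °C, argon sparge
Reagents that add atoms: none
Why: Ring-closing metathesis joins the two monosubstituted olefins with loss of ethene, helped by the free allylic hydroxyl and the turn imposed by the cis-oxirane, and E geometry is expected because a Z alkene would force the quaternary C-6 and the branched C-3 into severe allylic strain.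

**Step 18**
Reactants: 25 4-hydroxybenzoic acid
Product: 27 4-[(tert-butyldimethylsilyl)oxy]benzoic acid, via bis-silyl derivative 26 (not isolated)
Conditions: TBSCl (2.4 equiv), imidazole, DMF, rt; then AcOH/THF/H2O (3:1:1), rt
Reagents that add atoms: tert-butyldimethylsilyl chloride, CC(C)(C)[Si](C)(C)Cl
Why: Exhaustive silylation followed by selective hydrolysis of the much more labile silyl ester leaves the phenol protected as its silyl ether.

**Step 19**
Reactants: 27 4-[(tert-butyldimethylsilyl)oxy]benzoic acid; 24 macrocyclic epoxy diol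
Product: 29 (1R,2R,3S,4E,6R,10S)-6-hydroxy-6,10-dimethyl-3-(propan-2-yl)-11-oxabicyclo[8.1.0]undec-4-en-2-yl 4-[(tert-butyldimethylsilyl)oxy]benzoate, via mixed anhydride 28 (not isolated)
Conditions: 2,4,6-trichlorobenzoyl chloride, Et3N, THF, rt; then 24, DMAP, toluene, rt → 40 °C
Reagents that add atoms: none
Why: Yamaguchi esterification acylates the secondary C-2 hydroxyl through the unhindered carbonyl of the mixed anhydride, while the tertiary allylic C-6 hydroxyl is too hindered to react.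

**Step 20**
Reactants: 29 silyl-protected ester
Product: 30 target CNP0278889.1
Conditions: TBAF (1.1 equiv), AcOH (1.2 equiv), THF, 0 °C
Reagents that add atoms: none
Why: Acetic-acid-buffered fluoride cleaves the phenolic silyl ether within minutes and leaves the aryl ester, the oxirane and the tertiary allylic alcohol intact.

**Compound list**
1 | (R)-(−)-linalool, (3R)-3,7-dimethylocta-1,6-dien-3-ol | C=C[C@](C)(O)CCC=C(C)C | starting material
2 | (3R)-3,7-dimethyl-3-[(triethylsilyl)oxy]octa-1,6-diene | C=C[C@](C)(O[Si](CC)(CC)CC)CCC=C(C)C | intermediate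
3 | (4R)-4-methyl-4-[(triethylsilyl)oxy]hex-5-enal | C=C[C@](C)(O[Si](CC)(CC)CC)CCC=O | intermediate
4 | (4R)-4-methyl-4-[(triethylsilyl)oxy]hex-5-en-1-ol | C=C[C@](C)(O[Si](CC)(CC)CC)CCCO | intermediate
5 | (3R)-6-iodo-3-methyl-3-[(triethylsilyl)oxy]hex-1-ene | C=C[C@](C)(O[Si](CC)(CC)CC)CCCI | intermediate
6 | (3R)-3-methyl-3-[(triethylsilyl)oxy]oct-1-en-7-yne | C=C[C@](C)(O[Si](CC)(CC)CC)CCCC#C | intermediate
7 | lithium acetylide of 6 | C=C[C@](C)(O[Si](CC)(CC)CC)CCCC#C[Li] | intermediate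
8 | methyl (7R)-7-methyl-7-[(triethylsilyl)oxy]non-8-en-2-ynoate | C=C[C@](C)(O[Si](CC)(CC)CC)CCCC#CC(=O)OC | intermediate
9 | methyl (2Z,7R)-3,7-dimethyl-7-[(triethylsilyl)oxy]nona-2,8-dienoate | C=C[C@](C)(O[Si](CC)(CC)CC)CCC/C(C)=C\C(=O)OC | intermediate
10 | (2Z,7R)-3,7-dimethyl-7-[(triethylsilyl)oxy]nona-2,8-dien-1-ol | C=C[C@](C)(O[Si](CC)(CC)CC)CCC/C(C)=C\CO | intermediate
11 | [(2R,3S)-3-methyl-3-{(4R)-4-methyl-4-[(triethylsilyl)oxy]hex-5-en-1-yl}oxiran-2-yl]methanol | C=C[C@](C)(O[Si](CC)(CC)CC)CCC[C@]1(C)O[C@@H]1CO | intermediate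
12 | (2S,3S)-3-methyl-3-{(4R)-4-methyl-4-[(triethylsilyl)oxy]hex-5-en-1-yl}oxirane-2-carbaldehyde | C=C[C@](C)(O[Si](CC)(CC)CC)CCC[C@]1(C)O[C@@H]1C=O | intermediate
13 | (R)-4-benzyl-1,3-oxazolidin-2-one | O=C1N[C@H](Cc2ccccc2)CO1 | starting material
14 | 3-methylbutanoyl chloride (isovaleryl chloride) | CC(C)CC(=O)Cl | starting material
15 | N-lithio derivative of 13 | [Li]N1[C@H](Cc2ccccc2)COC1=O | intermediate
16 | (4R)-4-benzyl-3-(3-methylbutanoyl)-1,3-oxazolidin-2-one | CC(C)CC(=O)N1[C@H](Cc2ccccc2)COC1=O | intermediate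
17 | (Z)-dibutylboron enolate of 16 | CC(C)/C=C(\OB(CCCC)CCCC)N1[C@H](Cc2ccccc2)COC1=O | intermediate
18 | (4R)-4-benzyl-3-[(2R)-2-{(R)-hydroxy[(2R,3S)-3-methyl-3-{(4R)-4-methyl-4-[(triethylsilyl)oxy]hex-5-en-1-yl}oxiran-2-yl]methyl}-3-methylbutanoyl]-1,3-oxazolidin-2-one | C=C[C@](C)(O[Si](CC)(CC)CC)CCC[C@]1(C)O[C@@H]1[C@H](O)[C@@H](C(C)C)C(=O)N1[C@H](Cc2ccccc2)COC1=O | intermediate
19 | triethylsilyl ether of 18 at the aldol hydroxyl | C=C[C@](C)(O[Si](CC)(CC)CC)CCC[C@]1(C)O[C@@H]1[C@H](O[Si](CC)(CC)CC)[C@@H](C(C)C)C(=O)N1[C@H](Cc2ccccc2)COC1=O | intermediate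
20 | (2S)-3-methyl-2-{(R)-[(2R,3S)-3-methyl-3-{(4R)-4-methyl-4-[(triethylsilyl)oxy]hex-5-en-1-yl}oxiran-2-yl][(triethylsilyl)oxy]methyl}butan-1-ol | C=C[C@](C)(O[Si](CC)(CC)CC)CCC[C@]1(C)O[C@@H]1[C@H](O[Si](CC)(CC)CC)[C@@H](C(C)C)CO | intermediate
21 | (2R)-3-methyl-2-{(R)-[(2R,3S)-3-methyl-3-{(4R)-4-methyl-4-[(triethylsilyl)oxy]hex-5-en-1-yl}oxiran-2-yl][(triethylsilyl)oxy]methyl}butanal | C=C[C@](C)(O[Si](CC)(CC)CC)CCC[C@]1(C)O[C@@H]1[C@H](O[Si](CC)(CC)CC)[C@@H](C(C)C)C=O | intermediate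
22 | (3R)-3-methyl-6-[(2S,3R)-2-methyl-3-{(1R,2S)-2-(propan-2-yl)-1-[(triethylsilyl)oxy]but-3-en-1-yl}oxiran-2-yl]-3-[(triethylsilyl)oxy]hex-1-ene | C=C[C@](C)(O[Si](CC)(CC)CC)CCC[C@]1(C)O[C@@H]1[C@H](O[Si](CC)(CC)CC)[C@@H](C(C)C)C=C | intermediate
23 | (1R,2S)-1-{(2R,3S)-3-[(4R)-4-hydroxy-4-methylhex-5-en-1-yl]-3-methyloxiran-2-yl}-2-(propan-2-yl)but-3-en-1-ol | C=C[C@](C)(O)CCC[C@]1(C)O[C@@H]1[C@H](O)[C@@H](C(C)C)C=C | intermediate
24 | (1R,2R,3S,4E,6R,10S)-6,10-dimethyl-3-(propan-2-yl)-11-oxabicyclo[8.1.0]undec-4-ene-2,6-diol | CC(C)[C@H]1/C=C/[C@](C)(O)CCC[C@]2(C)O[C@@H]2[C@@H]1O | intermediate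
25 | 4-hydroxybenzoic acid | OC(=O)c1ccc(O)cc1 | starting material
26 | tert-butyldimethylsilyl 4-[(tert-butyldimethylsilyl)oxy]benzoate | CC(C)(C)[Si](C)(C)OC(=O)c1ccc(O[Si](C)(C)C(C)(C)C)cc1 | intermediate
27 | 4-[(tert-butyldimethylsilyl)oxy]benzoic acid | OC(=O)c1ccc(O[Si](C)(C)C(C)(C)C)cc1 | intermediate
28 | 4-[(tert-butyldimethylsilyl)oxy]benzoic 2,4,6-trichlorobenzoic anhydride | O=C(OC(=O)c1c(Cl)cc(Cl)cc1Cl)c1ccc(O[Si](C)(C)C(C)(C)C)cc1 | intermediate
29 | (1R,2R,3S,4E,6R,10S)-6-hydroxy-6,10-dimethyl-3-(propan-2-yl)-11-oxabicyclo[8.1.0]undec-4-en-2-yl 4-[(tert-butyldimethylsilyl)oxy]benzoate | CC(C)[C@H]1/C=C/[C@](C)(O)CCC[C@]2(C)O[C@@H]2[C@@H]1OC(=O)c1ccc(O[Si](C)(C)C(C)(C)C)cc1 | intermediate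
30 | (1R,2R,3S,4E,6R,10S)-6-hydroxy-6,10-dimethyl-3-(propan-2-yl)-11-oxabicyclo[8.1.0]undec-4-en-2-yl 4-hydroxybenzoate (CNP0278889.1) | CC(C)[C@H]1/C=C/[C@](C)(O)CCC[C@]2(C)O[C@@H]2[C@@H]1OC(=O)c1ccc(O)cc1 | target

**Totals**
Total step count: 20. Longest linear sequence: 18 steps (steps 1–9, 11–17, 19, 20 from linalool); steps 10 and 18 are side branches.

**Steps most likely to fail**

Step 17 (ring-closing metathesis). A strained ten-membered ring must close between two hindered olefins, so oligomers or the Z isomer may dominate. The fallback closes the same C-4=C-5 bond by an intramolecular Julia–Kocienski olefination and sets out from alcohol 20. Mitsunobu thioetherification with 1-phenyl-1H-tetrazole-5-thiol (PPh3, DIAD, THF) gives the tetrazolyl sulfide F1, and oxidation (30% H2O2, (NH4)6Mo7O24·4H2O, EtOH) gives the tetrazolyl sulfone F2. Ozonolysis of its only alkene (O3, CH2Cl2, −78 °C; PPh3) gives the non-enolisable α-silyloxy sulfone aldehyde F3. Slow addition of F3 to KN(SiMe3)2 in DME at −60 °C and 1 mM closes the ring to the E-configured macrocyclic bis(triethylsilyl) ether F4. TBAF in THF then returns to the route at diol 24.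

Step 11 (aldol with the epoxy aldehyde). The boron Lewis acid may open the oxirane, or the sensitive aldehyde 12 may decompose. The fallback forms the same C-2–C-3 bond by carbonyl allylation and sets out from aldehyde 12. The reagent is (Z)-(4-methylpent-2-en-1-yl)diisopinocampheylborane, made in the flask from cis-4-methylpent-2-ene (n-BuLi/KOt-Bu, THF, −78 → −50 °C), then (+)-Ipc2BOMe (the antipode derived from (−)-α-pinene) and BF3·OEt2; it is added at −78 °C with NaBO3·4H2O work-up. The Z geometry gives the 2,3-syn relationship through a chair transition state and the pinene-derived ligands select the aldehyde face, giving the homoallylic alcohol F5, which already carries the C-4 vinyl group. Silylation (TESCl, imidazole, DMAP, DMF) returns to the route at diene 22 and bypasses compounds 16–21.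

Step 13 (reductive removal of the auxiliary). The imide carries an α-isopropyl and a β-silyloxy group, so hydride may attack the ring carbonyl instead. The fallback sets out from imide 19. Lithium ethanethiolate (EtSH, n-BuLi, THF, 0 °C) displaces the auxiliary and gives the S-ethyl thioester F6. Partial reduction with i-Bu2AlH (CH2Cl2, −78 °C) gives the aldehyde directly, returning to the route at aldehyde 21 and bypassing alcohol 20.

**Further compounds**
F1 | step 17 | tetrazolyl sulfide: 20 with OH replaced by (1-phenyl-1H-tetrazol-5-yl)sulfanyl | C=C[C@](C)(O[Si](CC)(CC)CC)CCC[C@]1(C)O[C@@H]1[C@H](O[Si](CC)(CC)CC)[C@@H](C(C)C)CSc1nnnn1-c1ccccc1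
F2 | step 17 | tetrazolyl sulfone: F1 oxidised at sulfur to the sulfone | C=C[C@](C)(O[Si](CC)(CC)CC)CCC[C@]1(C)O[C@@H]1[C@H](O[Si](CC)(CC)CC)[C@@H](C(C)C)CS(=O)(=O)c1nnnn1-c1ccccc1
F3 | step 17 | sulfone aldehyde: F2 with the vinyl group cleaved to the (2R)-2-methyl-2-[(triethylsilyl)oxy] aldehyde | O=C[C@](C)(O[Si](CC)(CC)CC)CCC[C@]1(C)O[C@@H]1[C@H](O[Si](CC)(CC)CC)[C@@H](C(C)C)CS(=O)(=O)c1nnnn1-c1ccccc1
F4 | step 17 | (1R,2R,3S,4E,6R,10S)-6,10-dimethyl-3-(propan-2-yl)-2,6-bis[(triethylsilyl)oxy]-11-oxabicyclo[8.1.0]undec-4-ene | CC(C)[C@H]1/C=C/[C@](C)(O[Si](CC)(CC)CC)CCC[C@]2(C)O[C@@H]2[C@@H]1O[Si](CC)(CC)CC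
F5 | step 11 | (1R,2S)-1-[(2R,3S)-3-methyl-3-{(4R)-4-methyl-4-[(triethylsilyl)oxy]hex-5-en-1-yl}oxiran-2-yl]-2-(propan-2-yl)but-3-en-1-ol | C=C[C@](C)(O[Si](CC)(CC)CC)CCC[C@]1(C)O[C@@H]1[C@H](O)[C@@H](C(C)C)C=C
F6 | step 13 | S-ethyl (2R)-3-methyl-2-{(R)-[(2R,3S)-3-methyl-3-{(4R)-4-methyl-4-[(triethylsilyl)oxy]hex-5-en-1-yl}oxiran-2-yl][(triethylsilyl)oxy]methyl}butanethioate | C=C[C@](C)(O[Si](CC)(CC)CC)CCC[C@]1(C)O[C@@H]1[C@H](O[Si](CC)(CC)CC)[C@@H](C(C)C)C(=O)SCC
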